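## Structural features

Penicanesin D is built from two six-membered rings joined through one methylene carbon: a pentasubstituted benzene (ring A) and a 4-hydroxy-2H-pyran-2-one (ring B). Around ring A the substituents are acetyl (C1), OH (C2), OH (C3), OCH3 (C4), H (C5) and the bridging CH2 (C6), so the bridge is ortho to the acetyl group, para to the C3 hydroxyl and meta to the methoxy group. In ring B the bridge sits on C3, between the lactone carbonyl C2 and the enolic C4–OH, and C6 carries a 2-hydroxypropyl chain whose carbinol carbon (S) is the only stereocenter and has no stereogenic neighbour. Fragile groups are the vinylogous acid of ring B (ambident at O4, C3 and C5), the catechol at C2/C3 of ring A (oxidised easily to an ortho-quinone and, because the bridge is para to O3, onward to a para-quinone methide), the β-hydroxyalkyl chain (dehydration into conjugation with ring B) and the enolisable aryl methyl ketone. The real difficulty is connectivity, not stereochemistry: the C6(ring A)–CH2–C3(ring B) link lies at the most hindered and electronically least accessible carbon of ring A (electrophiles go to C5), and the three oxygens of ring A must end up differentiated. The key step exploits two facts: in a 2,3,4-trioxygenated acetophenone, C6 is the only C–H ortho to the C1 acetyl carbonyl, and C3 of ring B carrying one extra carbon with a leaving group is a latent exo-methylene Michael acceptor.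

## Logic of the disconnections

**10 to 8.** No skeletal bond is cut; the O–H bonds at O2 and O3 of ring A are read backwards as O–CH3 bonds. The reason is that ring A with three methyl ethers is a commercial arene and has no free ortho-hydroxyl to tie up the acetyl oxygen or the metal in the key step. The gain is that ring A needs no protecting-group steps. The demand on the forward step is cleavage of the methyl ethers at O2 and O3 but not at O4, next to ring B and a free carbinol; chelation of boron by the acetyl oxygen, then by O2, should provide this.

**8 to 6 and 7 (key disconnection).** The bond cut is C6(ring A)–CH2, not the CH2–C3(ring B) bond of the usual benzylation. In one sentence: the acetyl group of 6 directs a rhodium catalyst to its only ortho C–H bond, which adds across the exocyclic C=CH2 of 7, released in the flask from 5. The reason for cutting here is that the acetyl group already present in the target marks exactly this carbon. The gain is large: ring A is bought complete, no benzylic halide or aldehyde has to be made, and the whole carbon skeleton is assembled in one operation. The demand is that the aryl–rhodium species outruns the other fates of the short-lived acceptor 7, and that C6 is chosen over the more electron-rich C5.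

**7 to 5 to 4.** 7 cannot be stored, so morpholine is added back across its C=CH2 bond to give the zwitterion 5; in 5 the C3(ring B)–CH2 bond is then cut (Mannich reaction). This attaches the bridge carbon to ring B at its most nucleophilic carbon without touching O4. The demand is mono-aminomethylation at C3 without a second pyranone adding to give a methylene-bis(pyranone).

**4 to 3.** The C–H bond at the carbinol carbon is cut (ketone reduction). This removes the only stereocenter and puts its control into a single reagent-controlled step. The demand is reduction of the side-chain methyl ketone with S selectivity, leaving the lactone and enol of ring B alone.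

**3 to 1 (via 2).** The bond cut is the side-chain C(=O)–CH2 bond. This leads back to the commercial pyranone 1, which already contains ring B with the right oxidation pattern. The demand is acylation at the 6-methyl carbon of the dianion 2, not at O4, C3 or C5, and no second addition to the new ketone. The starting materials are 1 and 6.

## Other disconnections considered

**Alternative 1:** (the first that comes to mind) cut the CH2–C3(ring B) bond. The forward key step is C-alkylation of the pyranonate of 4 with the benzylic bromide A1, made by radical bromination of A2, the Friedel–Crafts acetylation product of 3,4,5-trimethoxytoluene; the O2/O3 methyl ethers are then cleaved as in step 5. The chosen plan is preferred on three grounds: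
- The pyranonate is ambident, so attack through O4 competes with attack through C3.
- The radical bromination of A2 has to distinguish the benzylic methyl group from the enolisable acetyl group and from the nucleophilic C5–H of the ring.
- A1 costs two extra steps on ring A, which the chosen plan buys complete.

**Alternative 2:** cut the same CH2–C3(ring B) bond, but in the oxidative, biomimetic sense. The forward key step is oxidation of catechol A3 to the ortho-quinone A4, tautomerisation to the para-quinone methide A5 (possible because the methyl group is para to O3) and conjugate addition of 4 through C3. It would need no protecting groups, but the chosen plan is preferred for mechanistic reasons: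
- The product is itself a catechol with a CH2 para to O3, so the oxidant cannot tell it from A3, and re-oxidation would lead to a second addition.
- A4 is also electrophilic at ring carbon C5, which opens direct arylation of the pyranonate.
- The electron-rich enol of 4 is itself open to the oxidant.
- The bond formed is the same as in Alternative 1, so it adds no new strategic element.

**Alternative 3:** cut C1–C2 and C5–C6 of ring A, building the benzene ring from open-chain precursors. The forward key step is a Diels–Alder reaction of ynone A6 with the silyl ketene acetal diene A7, followed by loss of methanol. The CH2 terminus of A7 should bond to the β-carbon of the ynone, which would place all six substituents and give an arene of the constitution of 9. The regiochemistry is defensible, but the chosen plan is preferred on step economy: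
- A7 is a tetra-oxygenated diene needing about three steps.
- A6 needs a C3-propargylation of the pyranone that competes with O-alkylation.
- The acidic OH of ring B would protonate A7 unless it is masked and later unmasked.
- The ring being built is commercially available with the right substitution pattern, so the ring construction would add steps and gain nothing.

Key step: step 4

Remark on the chemistry: the descriptor of the single stereocenter read from the SMILES is S; compounds 1 and 6, N-methoxy-N-methylacetamide and 4,4'-methylenedimorpholine are taken to be commercial.

## Route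

Step 1
Reactants: 1 4-hydroxy-6-methyl-2H-pyran-2-one (triacetic acid lactone)
Product: 3 4-hydroxy-6-(2-oxopropyl)-2H-pyran-2-one, via dilithium dianion of the pyranone 2 (not isolated)
Conditions: LiN(i-Pr)2 (2.2 equiv), THF, −78 °C; then MeC(O)N(OMe)Me (1.1 equiv), −78 → 0 °C; 1 M HCl
Reagents that add atoms: N-methoxy-N-methylacetamide, CC(=O)N(C)OC
Why: Acylation of a 4-hydroxypyranone dianion at its most basic carbon, the former 6-methyl group (vinylogous Claisen-type C-acylation); the N-methoxy-N-methylamide keeps the adduct as a lithium chelate until the quench, so the ketone is released only on work-up and should not be attacked twice.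

Step 2
Reactants: 3 4-hydroxy-6-(2-oxopropyl)-2H-pyran-2-one
Product: 4 4-hydroxy-6-[(2S)-2-hydroxypropyl]-2H-pyran-2-one
Conditions: (S)-selective alcohol dehydrogenase (ketoreductase class), NAD+ (cat.), i-PrOH (10 vol %), KH2PO4/K2HPO4 buffer pH 7.0, 30 °C
Reagents that add atoms: none
Why: Biocatalytic carbonyl reduction with isopropanol as the coupled hydride source; enzymes of this class that deliver hydride to the re face of methyl ketones bearing a larger second substituent should give the S carbinol, so the enzyme pocket sets the stereocenter, and the lactone and enol of ring B are not substrates.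

Step 3
Reactants: 4 4-hydroxy-6-[(2S)-2-hydroxypropyl]-2H-pyran-2-one
Product: 5 4-hydroxy-6-[(2S)-2-hydroxypropyl]-3-(morpholin-4-ylmethyl)-2H-pyran-2-one (zwitterion)
Conditions: 4,4'-methylenedimorpholine (1.05 equiv), EtOH, 0 °C → rt
Reagents that add atoms: 4,4'-methylenedimorpholine, C1COCCN1CN1CCOCC1
Why: Mannich reaction; the acidic pyranone activates the aminal as the aminomethylating electrophile, and C3, between the lactone carbonyl and the enol, is the most nucleophilic carbon of a 4-hydroxy-2-pyranone; the zwitterion should precipitate, which limits a second addition.

Step 4
Reactants: 5 4-hydroxy-6-[(2S)-2-hydroxypropyl]-3-(morpholin-4-ylmethyl)-2H-pyran-2-one; 6 1-(2,3,4-trimethoxyphenyl)ethan-1-one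
Product: 8 3-[(2-acetyl-3,4,5-trimethoxyphenyl)methyl]-4-hydroxy-6-[(2S)-2-hydroxypropyl]-2H-pyran-2-one, via 6-[(2S)-2-hydroxypropyl]-3-methylidene-2H-pyran-2,4(3H)-dione 7 (not isolated)
Conditions: 6 (3 equiv), [Cp*RhCl2]2 (2.5 mol %), AgSbF6 (10 mol %), NaO2CCMe3 (20 mol %), Me3CCO2H (1 equiv), ClCH2CH2Cl/(CF3)2CHOH 4:1, 90 °C, slow addition of 5
Reagents that add atoms: none
Why: Proposed new method: AgSbF6 and pivalate turn [Cp*RhCl2]2 into a cationic trivalent rhodium pivalate that binds the acetyl oxygen of 6 and cleaves the only C–H bond ortho to it, at C6 of ring A, by concerted metalation–deprotonation, while zwitterionic 5 loses morpholine from its pyranonate (E1cB) and so feeds the exo-methylene dione 7 into the solution at a low stationary concentration. The doubly activated C=CH2 of 7 inserts into the aryl–Rh bond with the aryl group going to the unsubstituted CH2 carbon (conjugate addition), and pivalic acid protonates the resulting O-bound rhodium pyranonate, which releases 8 and the rhodium pivalate in a redox-neutral cycle. The closest known reaction types are the ketone-directed ortho C–H conjugate addition of aryl ketones to maleimides and enones with [Cp*RhCl2]2/AgSbF6 or [RuCl2(p-cymene)]2/AgSbF6, and the Michael trapping of methylene pyrandiones set free from Mannich bases of 4-hydroxypyranones; interception of such a transient acceptor by a cyclometalated ketone is the new element. The step closes no ring and creates no stereocenter, and the carbinol carbon of 5 is a spectator. It needs site selectivity for C6 over the electronically favoured C5, which chelation secures because cyclometalation can only reach the position ortho to the carbonyl group, while the acetyl group and the weakly acidic medium slow the uncatalysed Friedel–Crafts attack at C5. It needs chemoselectivity for aryl–C bond formation over self-condensation of 7, which slow addition of 5, the excess of 6 and the blocked C3 of 5 secure, and a second alkylation is excluded because 8 has no C–H left ortho to the acetyl group.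

Step 5
Reactants: 8 3-[(2-acetyl-3,4,5-trimethoxyphenyl)methyl]-4-hydroxy-6-[(2S)-2-hydroxypropyl]-2H-pyran-2-one
Product: 10 Penicanesin D, 3-[(2-acetyl-3,4-dihydroxy-5-methoxyphenyl)methyl]-4-hydroxy-6-[(2S)-2-hydroxypropyl]-2H-pyran-2-one, via boron-bound 2-hydroxy-3,4-dimethoxy intermediate 9 (not isolated)
Conditions: BCl3 (6 equiv), CH2Cl2, −78 °C → rt; then H2O
Reagents that add atoms: none
Why: Chelation-controlled Lewis acid ether cleavage; boron held between the acetyl oxygen and O2 should cleave the O2 methyl ether first, the resulting aryloxyboron then reaches the neighbouring O3 methyl ether and closes a cyclic catechol borate, while the O4 methyl ether, para to the acyl group and outside any chelate, should survive; the stereocenter is carried as a borate ester and released unchanged on hydrolysis.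

## Compound list

1 | 4-hydroxy-6-methyl-2H-pyran-2-one (triacetic acid lactone) | CC1=CC(O)=CC(=O)O1 | starting material
2 | dilithium dianion of 1 (charges at O4 and the former 6-methyl carbon) | [Li+].[Li+].[CH2-]C1=CC([O-])=CC(=O)O1 | intermediate
3 | 4-hydroxy-6-(2-oxopropyl)-2H-pyran-2-one | CC(=O)CC1=CC(O)=CC(=O)O1 | intermediate
4 | 4-hydroxy-6-[(2S)-2-hydroxypropyl]-2H-pyran-2-one | C[C@H](O)CC1=CC(O)=CC(=O)O1 | intermediate
5 | 4-hydroxy-6-[(2S)-2-hydroxypropyl]-3-(morpholin-4-ylmethyl)-2H-pyran-2-one (zwitterion, drawn neutral) | C[C@H](O)CC1=CC(O)=C(CN2CCOCC2)C(=O)O1 | intermediate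
6 | 1-(2,3,4-trimethoxyphenyl)ethan-1-one | COc1ccc(C(C)=O)c(OC)c1OC | starting material
7 | 6-[(2S)-2-hydroxypropyl]-3-methylidene-2H-pyran-2,4(3H)-dione | C[C@H](O)CC1=CC(=O)C(=C)C(=O)O1 | intermediate
8 | 3-[(2-acetyl-3,4,5-trimethoxyphenyl)methyl]-4-hydroxy-6-[(2S)-2-hydroxypropyl]-2H-pyran-2-one | COc1cc(Cc2c(O)cc(C[C@H](C)O)oc2=O)c(C(C)=O)c(OC)c1OC | intermediate
9 | 3-[(2-acetyl-3-hydroxy-4,5-dimethoxyphenyl)methyl]-4-hydroxy-6-[(2S)-2-hydroxypropyl]-2H-pyran-2-one (held as its chloroborates in the flask, drawn boron-free) | COc1cc(Cc2c(O)cc(C[C@H](C)O)oc2=O)c(C(C)=O)c(O)c1OC | intermediate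
10 | Penicanesin D, 3-[(2-acetyl-3,4-dihydroxy-5-methoxyphenyl)methyl]-4-hydroxy-6-[(2S)-2-hydroxypropyl]-2H-pyran-2-one | COc1cc(Cc2c(O)cc(C[C@H](C)O)oc2=O)c(C(C)=O)c(O)c1O | target

## Step count and least certain steps

Total step count: 5. Longest linear sequence: 5 steps (1 → 3 → 4 → 5 → 8 → 10; 6 enters at step 4).

**Step 4 (key step, proposed new method).** The most likely failure is loss of the transient acceptor 7 before it meets the aryl–rhodium species. That species is present only at catalyst concentration and the ketone is a weak directing group, so 7 may instead dimerise, add oxygen nucleophiles, or be attacked by C5 of 6 without the catalyst. Hydrogen transfer from the carbinol to 7 at rhodium could also erode the stereocenter. The fallback uses known chemistry, sets out from 4 and comes back at 8. Commercial 2-bromo-3,4,5-trimethoxybenzaldehyde is coupled with tributyl(1-ethoxyvinyl)stannane (Pd(PPh3)4, toluene, 100 °C; Stille coupling) to give 2-(1-ethoxyethenyl)-3,4,5-trimethoxybenzaldehyde F1. Dilute acid (1 M HCl, THF) hydrolyses the enol ether to 2-acetyl-3,4,5-trimethoxybenzaldehyde F2. F2, 4 and diethyl 2,6-dimethyl-1,4-dihydropyridine-3,5-dicarboxylate (Hantzsch ester) with catalytic L-proline in EtOH then undergo the three-component reductive alkylation of 4-hydroxypyranones. Knoevenagel condensation at C3 of ring B gives 3-[(2-acetyl-3,4,5-trimethoxyphenyl)methylidene]-6-[(2S)-2-hydroxypropyl]-2H-pyran-2,4(3H)-dione F3, which the dihydropyridine reduces in the flask by conjugate hydride transfer, and the route is rejoined at 8.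

**Step 5.** The most likely failure is loss of selectivity among the three methyl ethers: the reaction may stall after O2 or go on to O4, because the second cleavage depends on boron reaching O3 from O2. Substitution or elimination at the carbinol through its chloroborate is a second risk. The fallback avoids any Lewis acid, sets out from 5 and comes back at 10. Commercial 1-(2,3,4-trihydroxyphenyl)ethan-1-one is methylated at O4 while O2/O3 are tied up as a borate (Na2B4O7, NaOH, Me2SO4, H2O) to give 1-(2,3-dihydroxy-4-methoxyphenyl)ethan-1-one F4. Benzylation (BnBr, K2CO3, DMF) gives 1-[2,3-bis(benzyloxy)-4-methoxyphenyl]ethan-1-one F5. F5 takes the place of 6 in step 4 and couples with 5 to give 3-{[2-acetyl-3,4-bis(benzyloxy)-5-methoxyphenyl]methyl}-4-hydroxy-6-[(2S)-2-hydroxypropyl]-2H-pyran-2-one F6. Hydrogenolysis (H2, 1 atm, Pd/C, EtOAc) should remove both benzyl groups and give 10.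

**Step 2.** The most likely failure is poor acceptance of the substrate by the enzyme, since 3 is an anionic pyranonate at pH 7; slow ring transformation of the polyketide-like 3 in buffer would lower conversion. The fallback replaces asymmetric reduction by resolution, sets out from 3 and comes back at 4. NaBH4 (MeOH, 0 °C) gives racemic 4-hydroxy-6-(2-hydroxypropyl)-2H-pyran-2-one F7. Lipase B of Candida antarctica with vinyl acetate in t-BuOMe should acetylate the R enantiomer, following the usual preference of this lipase when the larger substituent outranks methyl, to give (2R)-1-(4-hydroxy-2-oxo-2H-pyran-6-yl)propan-2-yl acetate F8. The unreacted S alcohol is 4, separated by chromatography, at the cost of at most half of the material.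

**Step 3.** The most likely failure is a second conjugate addition: 5 can lose morpholine in solution, and unreacted 4 would add to the resulting acceptor to give a methylene-bis(pyranone). The fallback changes the precursor of 7, sets out from 4 and comes back at 8. Compound 4, paraformaldehyde and 4-methylbenzenesulfinic acid (EtOH/H2O, rt) should give 4-hydroxy-6-[(2S)-2-hydroxypropyl]-3-{[(4-methylphenyl)sulfonyl]methyl}-2H-pyran-2-one F9. F9 is not a zwitterion and cannot revert by a retro-Mannich path. Under the conditions of step 4 with NaO2CCMe3 (1 equiv) it should lose sulfinate to give 7, which is converted into 8 as in step 4.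

## Further compounds

F1 | step 4 | 2-(1-ethoxyethenyl)-3,4,5-trimethoxybenzaldehyde | CCOC(=C)c1c(C=O)cc(OC)c(OC)c1OC
F2 | step 4 | 2-acetyl-3,4,5-trimethoxybenzaldehyde | CC(=O)c1c(C=O)cc(OC)c(OC)c1OC
F3 | step 4 | 3-[(2-acetyl-3,4,5-trimethoxyphenyl)methylidene]-6-[(2S)-2-hydroxypropyl]-2H-pyran-2,4(3H)-dione | COc1cc(C=C2C(=O)C=C(C[C@H](C)O)OC2=O)c(C(C)=O)c(OC)c1OC
F4 | step 5 | 1-(2,3-dihydroxy-4-methoxyphenyl)ethan-1-one | COc1ccc(C(C)=O)c(O)c1O
F5 | step 5 | 1-[2,3-bis(benzyloxy)-4-methoxyphenyl]ethan-1-one | COc1ccc(C(C)=O)c(OCc2ccccc2)c1OCc1ccccc1
F6 | step 5 | 3-{[2-acetyl-3,4-bis(benzyloxy)-5-methoxyphenyl]methyl}-4-hydroxy-6-[(2S)-2-hydroxypropyl]-2H-pyran-2-one | COc1cc(Cc2c(O)cc(C[C@H](C)O)oc2=O)c(C(C)=O)c(OCc2ccccc2)c1OCc1ccccc1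
F7 | step 2 | racemic 4-hydroxy-6-(2-hydroxypropyl)-2H-pyran-2-one | CC(O)CC1=CC(O)=CC(=O)O1
F8 | step 2 | (2R)-1-(4-hydroxy-2-oxo-2H-pyran-6-yl)propan-2-yl acetate | C[C@@H](OC(C)=O)CC1=CC(O)=CC(=O)O1
F9 | step 3 | 4-hydroxy-6-[(2S)-2-hydroxypropyl]-3-{[(4-methylphenyl)sulfonyl]methyl}-2H-pyran-2-one | Cc1ccc(cc1)S(=O)(=O)CC1=C(O)C=C(C[C@H](C)O)OC1=O
A1 | alternative 1 | 1-[6-(bromomethyl)-2,3,4-trimethoxyphenyl]ethan-1-one | COc1cc(CBr)c(C(C)=O)c(OC)c1OC
A2 | alternative 1 | 1-(2,3,4-trimethoxy-6-methylphenyl)ethan-1-one | COc1cc(C)c(C(C)=O)c(OC)c1OC
A3 | alternative 2 | 1-(2,3-dihydroxy-4-methoxy-6-methylphenyl)ethan-1-one | COc1cc(C)c(C(C)=O)c(O)c1O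
A4 | alternative 2 | 3-acetyl-6-methoxy-4-methylcyclohexa-3,5-diene-1,2-dione | COC1=CC(C)=C(C(C)=O)C(=O)C1=O
A5 | alternative 2 | 3-acetyl-2-hydroxy-6-methoxy-4-methylidenecyclohexa-2,5-dien-1-one | COC1=CC(=C)C(C(C)=O)=C(O)C1=O
A6 | alternative 3 | 4-hydroxy-6-[(2S)-2-hydroxypropyl]-3-(4-oxopent-2-yn-1-yl)-2H-pyran-2-one | CC(=O)C#CCc1c(O)cc(C[C@H](C)O)oc1=O
A7 | alternative 3 | trimethyl[(1,2,3-trimethoxybuta-1,3-dien-1-yl)oxy]silane | C=C(OC)C(OC)=C(OC)O[Si](C)(C)C
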